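Compound numbers 1–27 are fixed by the order of first appearance in the steps; 27 is the target.

## Analysis of the target

Compound 27 is a humulane sesquiterpenoid built on a single 11-membered carbocycle. The ring is numbered here C1 (alkene carbon bearing CO2H), C2 (alkene CH), C3 (CH–OBz), C4 (CMe2), C5–C7 (CH2), C8 (methyl-bearing epoxide carbon), C9 (epoxide CH), C10 and C11 (CH2). The only alkene, C1=C2, is E by the CIP rules but ring-cis: C11 and C3 lie on the same side, and the carboxyl group is trans to C3. There are three stereocentres, C3 (R), C8 (R) and C9 (R). C8 and C9 are tied together by the trans-epoxide (C7 and C10 on opposite faces), so both come from one face-selective epoxidation of an E alkene. C3 is five bonds from the epoxide in either direction around the ring and has no neighbour that could relay stereochemical information. The sensitive groups are the trisubstituted epoxide (acid and Lewis acid, and a carboxyl group within reach), the benzoate (hydroxide, alkoxide) and the allylic C3–O bond. The hard parts are the closure of an 11-membered ring, the neopentylic carbinol C3 beside the quaternary C4, and the configuration of C3 relative to a remote epoxide. The strategy rests on the C3 carbinol standing next to the gem-dimethyl carbon C4 with plain C5H2–C6H2 beyond it. That is what γ-addition of a prenyl-type allylmetal to an aldehyde leaves once the new C5=C6 alkene is saturated. C3–C4 is also the bond that nature closes on the way to humulene, and the transient C5=C6 alkene sits where humulene has one.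

## Retrosynthetic reasoning

27 ⇒ 26 ⇒ 25 ⇒ 24. No skeletal bond is cut. The acid is masked as the 2-(trimethylsilyl)ethyl ester 26, which falls apart on attack at silicon and so needs neither acid (epoxide) nor hydroxide (benzoate). The benzoate is put on the free alcohol 25 only after the last reduction, and the C5–C6 single bond of 25 is traced to the C5=C6 alkene of 24. That alkene is what makes the next cut possible. Forward, a disubstituted alkene has to be reduced beside a conjugated trisubstituted one, and a neopentylic alcohol acylated.

24 ⇒ 22 (through 23). The C3–C4 bond is cut. It is the one ring bond whose formation gives the quaternary carbon, the carbinol and the ring in a single event. A cut at C1=C2 would ask a ring-closing olefination for a ring-cis trisubstituted enoate in a medium ring, and the sp3–sp3 bonds C6–C7 and C10–C11 have no function to activate them. The gain is an open chain on which the epoxide can be set without ring constraints. Forward, the tertiary allylic carbonate must be turned into a nucleophile (umpolung) that reacts through its substituted terminus C4, closes the ring faster than it oligomerises, and takes the Si face of the aldehyde.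

22 ⇒ 21 ⇒ 20. The aldehyde is taken back to the primary allylic alcohol, which is the oxidation level that survives an oxidative epoxidation. The epoxide is taken back to the E C8=C9 alkene of 20. Both epoxide stereocentres then come from one reagent-controlled step, which must pick the one electron-rich alkene out of three and one of its faces.

20 ⇒ 17 + 19 (released from 18). The C1=C2 bond is cut by a Wittig disconnection. An α-substituted ester ylide gives the ester trans to C3, which is the ring-cis geometry of 27, and 19 brings C2 and C3 with the oxygen in place.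

17 ⇒ 12 + 15, and 15 ⇒ 13 + 14. The C11–C1 bond is cut between the ylide carbon and a primary iodide. The same phosphorus that makes C1 nucleophilic here serves the olefination above, and 15 brings the fluoride-labile ester.

12 ⇒ 11 ⇒ 10 ⇒ 9 ⇒ 8 ⇒ 6 + 7. After functional-group changes (iodide, silyl ether, carbonate), the E C5=C6 alkene is traced to the alkyne of 8, and the C6–C7 bond is cut between the terminal alkyne 7 and the allylic bromide 6. Compound 7 holds C4, both methyl groups, the oxygen, C5 and C6 in one piece, and its propargylic hydroxyl directs the reduction that sets the E alkene.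

6 ⇒ 5 ⇒ 4 ⇒ 3 + 2, and 3 ⇐ 1. The C8=C9 bond is cut by a second Wittig disconnection. The stabilised ylide 2 brings C7, C8 and the methyl group and gives the E geometry that the trans-epoxide requires.

## Alternatives that were turned down

Alternative 1: Grob fragmentation of a fused bicycle.
- Disconnection: a transannular C3–C8 bond is added to the ring. This turns the 11-membered dienone A2 (methyl 4,4,8-trimethyl-3-oxocycloundeca-1,8-diene-1-carboxylate, C1=C2 ring-cis, C8=C9 E) into the cis-fused six–seven hydroxy mesylate A1, with a tertiary hydroxyl on the ring-fusion carbon C3, a methyl on the ring-fusion carbon C8 and a mesylate on C9.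
- Forward key step: a hindered alkoxide base deprotonates the C3 hydroxyl of A1, and the alkoxide pushes out the C9 mesylate through the anti-periplanar C3–C8 bond, giving the C3 ketone and the C8=C9 alkene of A2.
- For it: the medium ring comes from two normal rings without high dilution. The fragmentation is stereospecific, so C8=C9 is E by design, and C1=C2 is ring-cis because it is born in a seven-membered ring. On the ring-forming event itself this route is more secure than the chosen one.
- Against it for 27: A2 has no stereocentre, so C3 (ketone reduction) and C8/C9 (epoxidation) would both be set by reagents on a flexible 11-membered ring, in two steps whose senses are not tied to each other. A1 needs three stereocentres in one relative arrangement that are then all destroyed, and its synthesis is long. The 4-oxo-2-enoate of A2 is a strong Michael acceptor in an alkoxide medium, and the methyl ester must finally be cleaved beside the benzoate.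
- Comparison: the chosen route accepts a riskier ring closure. In return it sets the epoxide on an open chain, creates C3 in the step that closes the ring, and carries an ester that fluoride removes.

Alternative 2: radical opening of the cyclobutane of caryophyllene oxide.
- Disconnection: the C2–C5 bond is added across the ring and the carboxyl carbon is taken back to an exocyclic methylene. This leads to caryophyllene oxide A3, a cheap terpene that holds all fifteen carbons and the epoxide in the right absolute configuration.
- Forward key step: an arylthiyl radical adds to the exocyclic methylene of A3. The tertiary cyclobutylcarbinyl radical at C1 opens by cleavage of the ring-fusion bond C2–C5, and hydrogen transfer to the secondary C5 radical gives the phenylthiomethyl cycloundecene A4.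
- For it: it is by far the shortest way to the carbocycle, there is no macrocyclisation, and C8 and C9 are bought, not made. On step count to the ring and on the epoxide configuration it is clearly stronger than the chosen route.
- Against it: A4 has no oxygen at C3 and the wrong oxidation level at the C1 substituent. A C–H oxidation would have to pick the neopentylic C3 methylene over C11 and over the sulfur-bearing carbon, and one of its two hydrogens, on a flexible ring with nothing to direct it. The sulfide must be taken up to the acid beside an epoxide. The radical has a second cyclobutane bond (C2–C3) to break, the ring radical can add across the ring, and the geometry of the new C1=C2 alkene is left to the fragmentation and to reversible thiyl addition.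
- Comparison: the chosen route offers the C3 oxygen and the carboxyl carbon at their final oxidation levels from the building blocks, every functional group placed by bond construction, and the C1=C2 geometry fixed by a Wittig reaction.

Alternative 3: enone–cyclobutene photocycloaddition and thermal ring expansion.
- Disconnection: the ring alkenes C1=C2 and C8=C9 of the dienone A7 (the 2-(trimethylsilyl)ethyl ester corresponding to A2) are exchanged, as in a formal metathesis, for the C2=C8 alkene of 3,7,7-trimethylcyclohept-2-en-1-one A5 and the C1=C9 alkene of 2-(trimethylsilyl)ethyl cyclobut-1-ene-1-carboxylate A6.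
- Forward key step: irradiation joins A5 and A6 through the C1–C2 and C8–C9 bonds in a [2+2] cycloaddition. Heating the crude mixture breaks the other two bonds of the new cyclobutane (C2–C8 and C1–C9), which inserts the four cyclobutene carbons into the seven-membered ring and gives A7.
- For it: two operations lead from two small achiral pieces to the complete skeleton, with the gem-dimethyl ketone and the fluoride-labile ester in place. On step economy nothing else comes close.
- Against it: the cycloaddition must be head-to-head (ester carbon to the enone α-carbon), and the regiochemistry of excited enones with electron-poor alkenes is not dependable. Cycloheptenones isomerise to the strained E isomer on irradiation and then dimerise or add unselectively. The thermal opening runs through a diradical, so it may return A5 and A6 or give other alkene geometries, while 27 needs C8=C9 E and C1=C2 ring-cis. A7, like A2, is achiral, so the whole stereochemical problem moves to reagent-controlled reactions on the 11-membered ring.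
- Comparison: the chosen route is much longer, but each of its bonds is formed with defined regiochemistry and geometry, and the stereocentres are introduced where control is best understood.

Key step: step 14

Remark on the chemistry: step 14 is written for the alkaloid pseudo-enantiomer that directs the allyl group to the Si face of C3; the sense of induction is to be established on the first run.

## Route

Step 1
Reactants: 1 3-(tert-butyldimethylsilyloxy)propan-1-ol; 2 ethyl 2-(triphenylphosphoranylidene)propanoate
Product: 4 ethyl (E)-5-(tert-butyldimethylsilyloxy)-2-methylpent-2-enoate, via 3-(tert-butyldimethylsilyloxy)propanal 3 (not isolated)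
Conditions: (COCl)2, DMSO, CH2Cl2, −78 °C; Et3N; then 2, −78 → 25 °C
Reagents that add atoms: none
Why: Swern oxidation gives the β-silyloxy aldehyde 3, which is prone to β-elimination and is therefore trapped in the same flask by the stabilised ylide 2 (Wittig reaction); α-methyl ester ylides give the E enoate with the ester trans to the chain, and this geometry later places C7 and C10 trans across the epoxide.

Step 2
Reactants: 4 ethyl (E)-5-(tert-butyldimethylsilyloxy)-2-methylpent-2-enoate
Product: 5 (E)-5-(tert-butyldimethylsilyloxy)-2-methylpent-2-en-1-ol
Conditions: i-Bu2AlH, CH2Cl2, −78 °C; aq. potassium sodium tartrate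
Reagents that add atoms: none
Why: 1,2-Reduction of the enoate by the aluminium hydride at low temperature gives the allylic alcohol without touching the alkene geometry or the silyl ether.

Step 3
Reactants: 5 (E)-5-(tert-butyldimethylsilyloxy)-2-methylpent-2-en-1-ol
Product: 6 tert-butyl[(E)-5-bromo-4-methylpent-3-enyloxy]dimethylsilane
Conditions: CBr4, PPh3, CH2Cl2, 0 °C
Reagents that add atoms: tetrabromomethane, BrC(Br)(Br)Br
Why: Appel bromination converts the primary allylic alcohol into the bromide by SN2 at carbon under neutral conditions, so neither allylic transposition nor E/Z isomerisation is expected.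

Step 4
Reactants: 6 tert-butyl[(E)-5-bromo-4-methylpent-3-enyloxy]dimethylsilane; 7 2-methylbut-3-yn-2-ol
Product: 8 (E)-9-(tert-butyldimethylsilyloxy)-2,6-dimethylnon-6-en-3-yn-2-ol
Conditions: CuI (20 mol %), NaI (20 mol %), Cs2CO3, DMF, 25 °C
Reagents that add atoms: none
Why: Alkylation of a terminal alkyne under catalysis by monovalent copper: the copper acetylide of 7 displaces the primary allylic bromide at its CH2 terminus (SN2) and forms C6–C7 as a skipped enyne; the free tertiary hydroxyl is tolerated and the carbonate base is too weak to isomerise the doubly activated C7 methylene.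

Step 5
Reactants: 8 (E)-9-(tert-butyldimethylsilyloxy)-2,6-dimethylnon-6-en-3-yn-2-ol
Product: 9 (3E,6E)-9-(tert-butyldimethylsilyloxy)-2,6-dimethylnona-3,6-dien-2-ol
Conditions: NaAlH2(OCH2CH2OMe)2, THF, 0 → 25 °C; aq. potassium sodium tartrate
Reagents that add atoms: none
Why: Hydroxyl-directed trans-hydroalumination of the propargylic alcohol (the alkoxyaluminium hydride delivers hydride within the molecule and the vinylalanate is protonated on work-up) gives the E allylic alcohol only; the isolated trisubstituted alkene and the silyl ether do not react.

Step 6
Reactants: 9 (3E,6E)-9-(tert-butyldimethylsilyloxy)-2,6-dimethylnona-3,6-dien-2-ol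
Product: 10 (3E,6E)-9-(tert-butyldimethylsilyloxy)-2,6-dimethylnona-3,6-dien-2-yl methyl carbonate
Conditions: n-BuLi, THF, −78 °C; ClCO2Me, −78 → 0 °C
Reagents that add atoms: methyl chloroformate, COC(=O)Cl
Why: The lithium alkoxide of the hindered tertiary allylic alcohol is acylated by the chloroformate at low temperature; this places the leaving group of the key step early, on a robust intermediate.

Step 7
Reactants: 10 (3E,6E)-9-(tert-butyldimethylsilyloxy)-2,6-dimethylnona-3,6-dien-2-yl methyl carbonate
Product: 11 (3E,6E)-9-hydroxy-2,6-dimethylnona-3,6-dien-2-yl methyl carbonate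
Conditions: HF·pyridine, pyridine, THF, 0 → 25 °C
Reagents that add atoms: none
Why: Buffered HF·pyridine removes the primary silyl ether by attack at silicon; the medium is too weakly acidic to ionise the tertiary allylic carbonate.

Step 8
Reactants: 11 (3E,6E)-9-hydroxy-2,6-dimethylnona-3,6-dien-2-yl methyl carbonate
Product: 12 (3E,6E)-9-iodo-2,6-dimethylnona-3,6-dien-2-yl methyl carbonate
Conditions: I2, PPh3, imidazole, CH2Cl2, 0 °C
Reagents that add atoms: iodine, II
Why: Appel-type iodination turns the primary alcohol into the iodide by SN2; the carbonate and both alkenes are inert.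

Step 9
Reactants: 13 2-(trimethylsilyl)ethanol; 14 (triphenylphosphoranylidene)ketene
Product: 15 2-(trimethylsilyl)ethyl 2-(triphenylphosphoranylidene)acetate
Conditions: toluene, 90 °C
Reagents that add atoms: none
Why: The alcohol adds across the cumulated ylide (Bestmann ylide) and gives the ester-stabilised ylide in one operation without any by-product; this supplies the fluoride-labile ester that the end of the route needs.

Step 10
Reactants: 12 (3E,6E)-9-iodo-2,6-dimethylnona-3,6-dien-2-yl methyl carbonate; 15 2-(trimethylsilyl)ethyl 2-(triphenylphosphoranylidene)acetate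
Product: 17 2-(trimethylsilyl)ethyl (5E,8E)-10-(methoxycarbonyloxy)-6,10-dimethyl-2-(triphenylphosphoranylidene)undeca-5,8-dienoate, via alkylated phosphonium iodide 16 (not isolated)
Conditions: MeCN, 80 °C; then CH2Cl2/0.5 M aq. NaOH, 0 °C
Reagents that add atoms: none
Why: C-Alkylation of the ester-stabilised ylide by the primary iodide (SN2) forms C11–C1 and gives the phosphonium iodide 16, which cold dilute NaOH deprotonates to the α-substituted ylide 17; the ylide ester and the tertiary carbonate withstand the brief basic wash.

Step 11
Reactants: 17 2-(trimethylsilyl)ethyl (5E,8E)-10-(methoxycarbonyloxy)-6,10-dimethyl-2-(triphenylphosphoranylidene)undeca-5,8-dienoate; 18 glycolaldehyde dimer (1,4-dioxane-2,5-diol)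
Product: 20 2-(trimethylsilyl)ethyl (2E,5E,8E)-2-(2-hydroxyethylidene)-10-(methoxycarbonyloxy)-6,10-dimethylundeca-5,8-dienoate, via glycolaldehyde 19 (not isolated)
Conditions: toluene, 80 °C
Reagents that add atoms: none
Why: On heating the dimer 18 releases glycolaldehyde 19, which undergoes Wittig olefination with the α-substituted ester ylide; such ylides give the E enoate (ester trans to CH2OH, so C11 and C3 cis), which is the ring-cis geometry of the target and also rules out butenolide formation.

Step 12
Reactants: 20 2-(trimethylsilyl)ethyl (2E,5E,8E)-2-(2-hydroxyethylidene)-10-(methoxycarbonyloxy)-6,10-dimethylundeca-5,8-dienoate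
Product: 21 2-(trimethylsilyl)ethyl (2E)-2-(2-hydroxyethylidene)-4-[(2R,3R)-3-[(E)-4-(methoxycarbonyloxy)-4-methylpent-2-en-1-yl]-3-methyloxiran-2-yl]butanoate
Conditions: 1,2:4,5-di-O-isopropylidene-β-D-erythro-hexo-2,3-diulo-2,6-pyranose (D-fructose-derived Shi ketone, 30 mol %), Oxone (2KHSO5·KHSO4·K2SO4), K2CO3, Bu4NHSO4, MeCN/CH2(OMe)2/aq. Na2B4O7 buffer, 0 °C
Reagents that add atoms: potassium peroxymonosulfate KHSO5 (active part of Oxone), [K+].[O-]S(=O)(=O)OO
Why: Shi epoxidation: the chiral dioxirane formed from the ketone and KHSO5 transfers oxygen through a spiro transition state to the only electron-rich alkene, trisubstituted C8=C9 (C5=C6 is disubstituted, neopentylic and deactivated by the allylic carbonate, and C1=C2 is conjugated with the ester); with the D-fructose-derived ketone an E alkene of this substitution pattern is attacked on the face that gives the (8R,9R) epoxide, in the same sense in which E-dialkyl alkenes give (R,R) epoxides.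

Step 13
Reactants: 21 2-(trimethylsilyl)ethyl (2E)-2-(2-hydroxyethylidene)-4-[(2R,3R)-3-[(E)-4-(methoxycarbonyloxy)-4-methylpent-2-en-1-yl]-3-methyloxiran-2-yl]butanoate
Product: 22 2-(trimethylsilyl)ethyl (2E)-4-[(2R,3R)-3-[(E)-4-(methoxycarbonyloxy)-4-methylpent-2-en-1-yl]-3-methyloxiran-2-yl]-2-(2-oxoethylidene)butanoate
Conditions: Dess–Martin periodinane, pyridine, CH2Cl2, 0 → 25 °C
Reagents that add atoms: none
Why: Dess–Martin oxidation of the primary allylic alcohol under pyridine buffering gives the enal without acid, so the epoxide, the carbonate and the E geometry (aldehyde trans to the ester, the thermodynamically preferred arrangement) are kept.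

Step 14
Reactants: 22 2-(trimethylsilyl)ethyl (2E)-4-[(2R,3R)-3-[(E)-4-(methoxycarbonyloxy)-4-methylpent-2-en-1-yl]-3-methyloxiran-2-yl]-2-(2-oxoethylidene)butanoate
Product: 24 2-(trimethylsilyl)ethyl (1E,3R,5E,8R,9R)-8,9-epoxy-3-hydroxy-4,4,8-trimethylcycloundeca-1,5-diene-1-carboxylate, via C6-allylindium 23 (not isolated)
Conditions: Pd(PPh3)4 (10 mol %), InI (2 equiv), cinchonine or cinchonidine (2 equiv, the pseudo-enantiomer chosen to give 24), THF, 25 °C, slow addition of 22 (final 2 mM); pH 7 phosphate buffer
Reagents that add atoms: none
Why: Proposed new method: Pd(PPh3)4 ionises the tertiary allylic carbonate of 22 with loss of CO2 and methoxide, InI reduces the π-allylpalladium to the allylindium 23 carrying the metal on the less substituted C6, and 23 adds to the C3 aldehyde through its γ-carbon C4 in a six-membered chair transition state, which forms the C3–C4 bond, the quaternary C4, the C3 carbinol and a C5=C6 alkene in one event; the closest known reaction types are the γ-selective Pd/InI umpolung allylation of aldehydes by prenyl-type carbonates (between molecules and in closures of five- and six-membered rings), chromium-mediated macrocyclic allylation of aldehydes, and the addition of cinchona-alkaloid-modified allylindium reagents to aldehydes, whose combination in a ligand-controlled 11-membered closure has not been shown. The ring closes in the carbonyl addition itself, 11-exo-trig at C3=O, and C4, C5 and C6 of the allyl unit all become ring atoms. γ-Attack is needed and is secured twice: indium prefers the secondary C6 to the tertiary C4, and the competing C3–C6 bond would close a more strained nine-membered ring. Ring closure must outrun chain growth between molecules, for which 22 is added slowly to a final 2 mM, and 1,2-addition to the enal is the normal course for allylindium reagents. C3 is the only new stereocentre: the allyl unit is achiral and the epoxide lies five bonds away in either direction, so the substrate gives little bias and the controlling element is the alkaloid held on indium through its alkoxide and quinuclidine nitrogen, which has to direct C4 to the Si face of the aldehyde to give 3R. The amine also tempers the Lewis acidity of trivalent indium toward the epoxide. The geometry of the new C5=C6 alkene (E with C7 equatorial in the chair) does not matter, because step 15 saturates it. Reagent control at C3 also upgrades the enantiomeric purity set in step 12, since material from the minor epoxide enantiomer ends mainly as a diastereomer that is removed.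

Step 15
Reactants: 24 2-(trimethylsilyl)ethyl (1E,3R,5E,8R,9R)-8,9-epoxy-3-hydroxy-4,4,8-trimethylcycloundeca-1,5-diene-1-carboxylate
Product: 25 2-(trimethylsilyl)ethyl (1E,3R,8R,9R)-8,9-epoxy-3-hydroxy-4,4,8-trimethylcycloundec-1-ene-1-carboxylate
Conditions: 2-nitrobenzenesulfonyl hydrazide, Et3N, CH2Cl2, 25 °C
Reagents that add atoms: none
Why: Diimide, generated in the flask from the sulfonyl hydrazide, transfers two hydrogens in a concerted syn fashion and is strongly sensitive to substitution, so the disubstituted, strained C5=C6 alkene should react before the trisubstituted, conjugated C1=C2 alkene; no metal or acid touches the epoxide or the allylic C3–O bond.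

Step 16
Reactants: 25 2-(trimethylsilyl)ethyl (1E,3R,8R,9R)-8,9-epoxy-3-hydroxy-4,4,8-trimethylcycloundec-1-ene-1-carboxylate
Product: 26 2-(trimethylsilyl)ethyl (1E,3R,8R,9R)-3-(benzoyloxy)-8,9-epoxy-4,4,8-trimethylcycloundec-1-ene-1-carboxylate
Conditions: BzCl, 4-(dimethylamino)pyridine, pyridine, CH2Cl2, 0 → 25 °C
Reagents that add atoms: benzoyl chloride, O=C(Cl)c1ccccc1
Why: Nucleophilic catalysis of acylation by 4-(dimethylamino)pyridine; the hydroxyl is neopentylic and needs the acylpyridinium, and the C3–O bond is not broken, so the configuration is kept.

Step 17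
Reactants: 26 2-(trimethylsilyl)ethyl (1E,3R,8R,9R)-3-(benzoyloxy)-8,9-epoxy-4,4,8-trimethylcycloundec-1-ene-1-carboxylate
Product: 27 (1E,3R,8R,9R)-3-(benzoyloxy)-8,9-epoxy-4,4,8-trimethylcycloundec-1-ene-1-carboxylic acid
Conditions: Bu4NF, THF, 0 °C; aq. NaH2PO4
Reagents that add atoms: none
Why: Fluoride attacks silicon and the 2-silylethyl ester fragments to ethene, Me3SiF and the carboxylate (β-elimination), a cleavage that needs neither acid nor hydroxide, so the epoxide and the benzoate should remain; the mildly acidic work-up gives 27.

## Compound list

1 | 3-(tert-butyldimethylsilyloxy)propan-1-ol | CC(C)(C)[Si](C)(C)OCCCO | starting material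
2 | ethyl 2-(triphenylphosphoranylidene)propanoate | CCOC(=O)C(C)=P(c1ccccc1)(c1ccccc1)c1ccccc1 | starting material
3 | 3-(tert-butyldimethylsilyloxy)propanal (formed in the flask) | CC(C)(C)[Si](C)(C)OCCC=O | intermediate
4 | ethyl (E)-5-(tert-butyldimethylsilyloxy)-2-methylpent-2-enoate | CCOC(=O)/C(C)=C/CCO[Si](C)(C)C(C)(C)C | intermediate
5 | (E)-5-(tert-butyldimethylsilyloxy)-2-methylpent-2-en-1-ol | OC/C(C)=C/CCO[Si](C)(C)C(C)(C)C | intermediate
6 | tert-butyl[(E)-5-bromo-4-methylpent-3-enyloxy]dimethylsilane | BrC/C(C)=C/CCO[Si](C)(C)C(C)(C)C | intermediate
7 | 2-methylbut-3-yn-2-ol | CC(C)(O)C#C | starting material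
8 | (E)-9-(tert-butyldimethylsilyloxy)-2,6-dimethylnon-6-en-3-yn-2-ol | CC(C)(O)C#CC/C(C)=C/CCO[Si](C)(C)C(C)(C)C | intermediate
9 | (3E,6E)-9-(tert-butyldimethylsilyloxy)-2,6-dimethylnona-3,6-dien-2-ol | CC(C)(O)/C=C/C/C(C)=C/CCO[Si](C)(C)C(C)(C)C | intermediate
10 | (3E,6E)-9-(tert-butyldimethylsilyloxy)-2,6-dimethylnona-3,6-dien-2-yl methyl carbonate | COC(=O)OC(C)(C)/C=C/C/C(C)=C/CCO[Si](C)(C)C(C)(C)C | intermediate
11 | (3E,6E)-9-hydroxy-2,6-dimethylnona-3,6-dien-2-yl methyl carbonate | COC(=O)OC(C)(C)/C=C/C/C(C)=C/CCO | intermediate
12 | (3E,6E)-9-iodo-2,6-dimethylnona-3,6-dien-2-yl methyl carbonate | COC(=O)OC(C)(C)/C=C/C/C(C)=C/CCI | intermediate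
13 | 2-(trimethylsilyl)ethanol | C[Si](C)(C)CCO | starting material
14 | (triphenylphosphoranylidene)ketene | O=C=C=P(c1ccccc1)(c1ccccc1)c1ccccc1 | starting material
15 | 2-(trimethylsilyl)ethyl 2-(triphenylphosphoranylidene)acetate | C[Si](C)(C)CCOC(=O)C=P(c1ccccc1)(c1ccccc1)c1ccccc1 | intermediate
16 | [(5E,8E)-10-(methoxycarbonyloxy)-6,10-dimethyl-1-oxo-1-[2-(trimethylsilyl)ethoxy]undeca-5,8-dien-2-yl]triphenylphosphonium iodide (formed in the flask; phosphonium carbon not configured) | COC(=O)OC(C)(C)/C=C/C/C(C)=C/CCC(C(=O)OCC[Si](C)(C)C)[P+](c1ccccc1)(c1ccccc1)c1ccccc1.[I-] | intermediate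
17 | 2-(trimethylsilyl)ethyl (5E,8E)-10-(methoxycarbonyloxy)-6,10-dimethyl-2-(triphenylphosphoranylidene)undeca-5,8-dienoate | COC(=O)OC(C)(C)/C=C/C/C(C)=C/CCC(C(=O)OCC[Si](C)(C)C)=P(c1ccccc1)(c1ccccc1)c1ccccc1 | intermediate
18 | glycolaldehyde dimer (1,4-dioxane-2,5-diol) | OC1COC(O)CO1 | starting material
19 | glycolaldehyde (formed in the flask) | OCC=O | intermediate
20 | 2-(trimethylsilyl)ethyl (2E,5E,8E)-2-(2-hydroxyethylidene)-10-(methoxycarbonyloxy)-6,10-dimethylundeca-5,8-dienoate | COC(=O)OC(C)(C)/C=C/C/C(C)=C/CC/C(C(=O)OCC[Si](C)(C)C)=C\CO | intermediate
21 | 2-(trimethylsilyl)ethyl (2E)-2-(2-hydroxyethylidene)-4-[(2R,3R)-3-[(E)-4-(methoxycarbonyloxy)-4-methylpent-2-en-1-yl]-3-methyloxiran-2-yl]butanoate | COC(=O)OC(C)(C)/C=C/C[C@@]1(C)O[C@@H]1CC/C(C(=O)OCC[Si](C)(C)C)=C\CO | intermediate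
22 | 2-(trimethylsilyl)ethyl (2E)-4-[(2R,3R)-3-[(E)-4-(methoxycarbonyloxy)-4-methylpent-2-en-1-yl]-3-methyloxiran-2-yl]-2-(2-oxoethylidene)butanoate | COC(=O)OC(C)(C)/C=C/C[C@@]1(C)O[C@@H]1CC/C(C(=O)OCC[Si](C)(C)C)=C\C=O | intermediate
23 | allylindium bound at C6, written as the iodide methoxide with the alkaloid left out (formed in the flask; C6 not configured) | CC(C)=CC([In](I)OC)C[C@@]1(C)O[C@@H]1CC/C(C(=O)OCC[Si](C)(C)C)=C\C=O | intermediate
24 | 2-(trimethylsilyl)ethyl (1E,3R,5E,8R,9R)-8,9-epoxy-3-hydroxy-4,4,8-trimethylcycloundeca-1,5-diene-1-carboxylate | CC1(C)/C=C/C[C@@]2(C)O[C@@H]2CC/C(C(=O)OCC[Si](C)(C)C)=C\[C@H]1O | intermediate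
25 | 2-(trimethylsilyl)ethyl (1E,3R,8R,9R)-8,9-epoxy-3-hydroxy-4,4,8-trimethylcycloundec-1-ene-1-carboxylate | CC1(C)CCC[C@@]2(C)O[C@@H]2CC/C(C(=O)OCC[Si](C)(C)C)=C\[C@H]1O | intermediate
26 | 2-(trimethylsilyl)ethyl (1E,3R,8R,9R)-3-(benzoyloxy)-8,9-epoxy-4,4,8-trimethylcycloundec-1-ene-1-carboxylate | CC1(C)CCC[C@@]2(C)O[C@@H]2CC/C(C(=O)OCC[Si](C)(C)C)=C\[C@H]1OC(=O)c1ccccc1 | intermediate
27 | (1E,3R,8R,9R)-3-(benzoyloxy)-8,9-epoxy-4,4,8-trimethylcycloundec-1-ene-1-carboxylic acid | CC1(C)CCC[C@@]2(C)O[C@@H]2CC/C(C(=O)O)=C\[C@H]1OC(=O)c1ccccc1 | target

## Step count and least certain steps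

Total step count: 17. Longest linear sequence: 16 (steps 1–8 and 10–17, from 1); step 9 is a one-step side branch.

Step 14 (key step, carries the label).
- What may go wrong: ring closure may lose out to allylation between molecules, because an 11-membered transition state pays in entropy and in transannular strain. β-Hydride loss from the π-allylpalladium to a diene is possible if transfer to indium is slow. The kinetic γ-adduct can revert on long contact with trivalent indium, which can also rearrange the epoxide. Most likely of all is weak facial selection at C3, since alkaloid-modified allylindium reagents are only known between molecules; their sense here cannot be predicted.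
- Fallback (known chemistry), setting out from 22 and returning at 24: the ring is closed with Pd(PPh3)4 and InI alone, without the alkaloid, so that nothing is asked of the step but the C3–C4 bond. Compound 24 is separated by chromatography from its C3 epimer, 2-(trimethylsilyl)ethyl (1E,3S,5E,8R,9R)-8,9-epoxy-3-hydroxy-4,4,8-trimethylcycloundeca-1,5-diene-1-carboxylate F1. F1 is oxidised with Dess–Martin periodinane to the ring enone, 2-(trimethylsilyl)ethyl (1E,5E,8R,9R)-8,9-epoxy-4,4,8-trimethyl-3-oxocycloundeca-1,5-diene-1-carboxylate F2. F2 is reduced with catecholborane and the (S)-methyl-CBS oxazaborolidine ((S)-1-methyl-3,3-diphenyltetrahydro-1H,3H-pyrrolo[1,2-c][1,3,2]oxazaborole) at −78 °C to 24. With the quaternary C4 as the large group the S catalyst should give 3R, though that assignment of large and small groups is not secure for a tert-alkyl alkenyl ketone.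

Step 10 (ylide alkylation).
- What may go wrong: an ester-stabilised ylide is a weak nucleophile and the iodide is unactivated, so the SN2 step is slow. On long heating, E2 elimination to a diene and ionisation of the tertiary allylic carbonate gain ground.
- Fallback, setting out from 12 and returning at 20: 13 is esterified with (diethoxyphosphoryl)acetic acid (carbodiimide coupling) to 2-(trimethylsilyl)ethyl 2-(diethoxyphosphoryl)acetate F3. Its sodium salt (NaH, DMF) is alkylated by 12 to 2-(trimethylsilyl)ethyl (5E,8E)-2-(diethoxyphosphoryl)-10-(methoxycarbonyloxy)-6,10-dimethylundeca-5,8-dienoate F4. Horner–Wadsworth–Emmons olefination of F4 with (tert-butyldimethylsilyloxy)acetaldehyde (NaH, THF, 0 °C) gives, after removal of the minor geometric isomer, 2-(trimethylsilyl)ethyl (2E,5E,8E)-2-[2-(tert-butyldimethylsilyloxy)ethylidene]-10-(methoxycarbonyloxy)-6,10-dimethylundeca-5,8-dienoate F5. Buffered HF·pyridine then gives 20. The phosphonate anion is a far better nucleophile than the ylide; the price is a less selective olefination and one more step.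

Step 15 (diimide reduction).
- What may go wrong: the site selectivity may be incomplete. The C5=C6 alkene is next to a quaternary carbon and may react slowly, so that reduction of the conjugated C1=C2 alkene begins before it is consumed.
- Fallback, setting out from 24 and returning at 26: the order is changed and the reagent class with it. Compound 24 is first benzoylated (BzCl, 4-(dimethylamino)pyridine, pyridine) to 2-(trimethylsilyl)ethyl (1E,3R,5E,8R,9R)-3-(benzoyloxy)-8,9-epoxy-4,4,8-trimethylcycloundeca-1,5-diene-1-carboxylate F6. F6 is then hydrogenated with H2 and RhCl(PPh3)3 in benzene, a catalyst that separates disubstituted from trisubstituted alkenes on steric grounds and does not need the free hydroxyl, to give 26.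

Step 17 (ester cleavage).
- What may go wrong: the basic fluoride source may cleave the benzoate, and on acidification the liberated carboxyl group may open the epoxide.
- Fallback, setting out from 25 and returning at 27: the silylethyl ester is cleaved before the benzoate exists. Bu4NF converts 25 into (1E,3R,8R,9R)-8,9-epoxy-3-hydroxy-4,4,8-trimethylcycloundec-1-ene-1-carboxylic acid F7. Excess BzCl with 4-(dimethylamino)pyridine in pyridine acylates both oxygen functions to benzoic (1E,3R,8R,9R)-3-(benzoyloxy)-8,9-epoxy-4,4,8-trimethylcycloundec-1-ene-1-carboxylic anhydride F8. The anhydride of F8 is hydrolysed selectively with aqueous NaHCO3 in THF to 27.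

Step 5 (with step 4).
- What may go wrong: the C7 methylene of the skipped enyne 8 is both propargylic and allylic and may isomerise to an allene or a conjugated enyne under the basic coupling or the hydride conditions. The coupling may go partly SN2′, and hydroalumination of the hindered tertiary alkoxide may stall.
- Fallback, setting out from 6 and 7 and returning at 9: the E alkene is made before the C6–C7 bond. Hydrostannation of 7 (Bu3SnH, PdCl2(PPh3)2 as catalyst, THF) gives (E)-2-methyl-4-(tributylstannyl)but-3-en-2-ol F9. Stille coupling of F9 with the allylic bromide 6 (Pd2(dba)3, AsPh3, THF, 50 °C) gives 9 directly, with no alkyne in the chain at any time.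

## Further compounds

F1 | step 14 | 2-(trimethylsilyl)ethyl (1E,3S,5E,8R,9R)-8,9-epoxy-3-hydroxy-4,4,8-trimethylcycloundeca-1,5-diene-1-carboxylate | CC1(C)/C=C/C[C@@]2(C)O[C@@H]2CC/C(C(=O)OCC[Si](C)(C)C)=C\[C@@H]1O
F2 | step 14 | 2-(trimethylsilyl)ethyl (1E,5E,8R,9R)-8,9-epoxy-4,4,8-trimethyl-3-oxocycloundeca-1,5-diene-1-carboxylate | CC1(C)/C=C/C[C@@]2(C)O[C@@H]2CC/C(C(=O)OCC[Si](C)(C)C)=C\C1=O
F3 | step 10 | 2-(trimethylsilyl)ethyl 2-(diethoxyphosphoryl)acetate | CCOP(=O)(OCC)CC(=O)OCC[Si](C)(C)C
F4 | step 10 | 2-(trimethylsilyl)ethyl (5E,8E)-2-(diethoxyphosphoryl)-10-(methoxycarbonyloxy)-6,10-dimethylundeca-5,8-dienoate | COC(=O)OC(C)(C)/C=C/C/C(C)=C/CCC(C(=O)OCC[Si](C)(C)C)P(=O)(OCC)OCC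
F5 | step 10 | 2-(trimethylsilyl)ethyl (2E,5E,8E)-2-[2-(tert-butyldimethylsilyloxy)ethylidene]-10-(methoxycarbonyloxy)-6,10-dimethylundeca-5,8-dienoate | COC(=O)OC(C)(C)/C=C/C/C(C)=C/CC/C(C(=O)OCC[Si](C)(C)C)=C\CO[Si](C)(C)C(C)(C)C
F6 | step 15 | 2-(trimethylsilyl)ethyl (1E,3R,5E,8R,9R)-3-(benzoyloxy)-8,9-epoxy-4,4,8-trimethylcycloundeca-1,5-diene-1-carboxylate | CC1(C)/C=C/C[C@@]2(C)O[C@@H]2CC/C(C(=O)OCC[Si](C)(C)C)=C\[C@H]1OC(=O)c1ccccc1
F7 | step 17 | (1E,3R,8R,9R)-8,9-epoxy-3-hydroxy-4,4,8-trimethylcycloundec-1-ene-1-carboxylic acid | CC1(C)CCC[C@@]2(C)O[C@@H]2CC/C(C(=O)O)=C\[C@H]1O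
F8 | step 17 | benzoic (1E,3R,8R,9R)-3-(benzoyloxy)-8,9-epoxy-4,4,8-trimethylcycloundec-1-ene-1-carboxylic anhydride | CC1(C)CCC[C@@]2(C)O[C@@H]2CC/C(C(=O)OC(=O)c3ccccc3)=C\[C@H]1OC(=O)c1ccccc1
F9 | step 5 | (E)-2-methyl-4-(tributylstannyl)but-3-en-2-ol | CCCC[Sn](CCCC)(CCCC)/C=C/C(C)(C)O
A1 | alternative 1 | cis-fused six–seven hydroxy mesylate, methyl ester, with OH on ring-fusion carbon C3, gem-dimethyl on C4, methyl on ring-fusion carbon C8 and mesylate on C9 anti to the C3–C8 bond (atom numbers of 27; racemic, one enantiomer drawn) | COC(=O)C1=C[C@@]2(O)C(C)(C)CCC[C@@]2(C)[C@H](OS(C)(=O)=O)CC1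
A2 | alternative 1 | methyl 4,4,8-trimethyl-3-oxocycloundeca-1,8-diene-1-carboxylate (C1=C2 ring-cis, C8=C9 E) | CC1(C)CCC/C(C)=C/CC/C(C(=O)OC)=C\C1=O
A3 | alternative 2 | caryophyllene oxide, (1R,4R,5R,9S) | C[C@@]12CC[C@@H]3[C@H](CC3(C)C)C(=C)CC[C@H]1O2
A4 | alternative 2 | 8,9-epoxy-4,4,8-trimethyl-1-(phenylthiomethyl)cycloundec-1-ene, (8R,9R), C1=C2 ring-cis | CC1(C)CCC[C@@]2(C)O[C@@H]2CC/C(CSc3ccccc3)=C\C1
A5 | alternative 3 | 3,7,7-trimethylcyclohept-2-en-1-one | CC1=CC(=O)C(C)(C)CCC1
A6 | alternative 3 | 2-(trimethylsilyl)ethyl cyclobut-1-ene-1-carboxylate | C[Si](C)(C)CCOC(=O)C1=CCC1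
A7 | alternative 3 | 2-(trimethylsilyl)ethyl 4,4,8-trimethyl-3-oxocycloundeca-1,8-diene-1-carboxylate (C1=C2 ring-cis, C8=C9 E) | CC1(C)CCC/C(C)=C/CC/C(C(=O)OCC[Si](C)(C)C)=C\C1=O
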